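Ring B is cut at C7–C8 and C9–C10, which leads back to a ring A vinylcyclohexene (diene C7=C6–C5=C10) and citraconic anhydride. The cut exploits the ring B pattern of the target: C20 on C10, H-9 and C17 on C8 share one face, C11 and O-8 the other, exactly what endo addition of a cis-dienophile leaves behind. One cycloaddition closes ring B, makes both bonds and sets C8, C9 and C10. Its precursor is the enantiopure diene, locked as the trans-fused 3,18-acetonide and built from 2-methylcyclohexane-1,3-dione. Afterwards the carbonyl on C9 becomes C11, and the carbonyl on C8 is exchanged for oxygen with retention.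

Key step: step 8

Remark on numbering and configuration: labdane numbering is used throughout, and α is the face that carries C20, β the other. In the target O-3, C19 (axial C4 methyl), C20, H-9 and C17 are α, while H-3, C18 (equatorial CH2OH, trans to O-3), H-5, C11 and O-8 are β. The descriptors are 3R,4S,5S,8S,9R,10R, and the diol acetonide is therefore the trans-fused 3,18-acetonide.

Remark (assumption): the ketoreductase of step 3 is taken to be found by screening a commercial enzyme panel for the (2S,3R) product.

Step 1
Reactants: 1 2-methylcyclohexane-1,3-dione; 2 formaldehyde (37% aqueous solution)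
Product: 3 2-(hydroxymethyl)-2-methylcyclohexane-1,3-dione
Conditions: aq. HCHO (5 equiv), H2O, rt
Reagents that add atoms: none
Why: Aldol addition (hydroxymethylation) of the enolic dione to formaldehyde, in which attack through oxygen is reversible and only the C-adduct accumulates, so the quaternary carbon (later C4) is made without the O-alkylation that hard alkylating agents give with this dione; the product is still achiral.

Step 2
Reactants: 3 2-(hydroxymethyl)-2-methylcyclohexane-1,3-dione
Product: 4 2-[(tert-butyldimethylsilyloxy)methyl]-2-methylcyclohexane-1,3-dione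
Conditions: TBSCl, imidazole, CH2Cl2, 0 °C to rt
Reagents that add atoms: tert-butyldimethylsilyl chloride C[Si](C)(Cl)C(C)(C)C
Why: Silyl ether formation at the primary alcohol under weakly basic conditions blocks loss of formaldehyde by retro-aldol cleavage in the aqueous reduction that follows.

Step 3
Reactants: 4 silyl ether dione
Product: 5 (2S,3R)-2-[(tert-butyldimethylsilyloxy)methyl]-3-hydroxy-2-methylcyclohexan-1-one
Conditions: ketoreductase (R-selective, from a commercial panel), NADP+ (cat.), i-PrOH, phosphate buffer pH 7, 30 °C
Reagents that add atoms: none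
Why: Enzymatic desymmetrising mono-reduction of a prochiral 2,2-disubstituted cyclohexane-1,3-dione, a reaction type established with yeast and with isolated ketoreductases: the active site selects one of the two enantiotopic carbonyl groups and one of its faces, which sets C3 as R and at the same time makes the quaternary carbon C4 S, with the hydroxyl trans to CH2OTBS and cis to the methyl group.

Step 4
Reactants: 5 hydroxy ketone
Product: 7 trans-fused acetonide ketone (4aS,8aR)-2,2,4a-trimethylhexahydro-1,3-benzodioxin-5-one, via diol ketone 6 (not isolated)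
Conditions: CSA (cat.), MeOH, rt; then Me2C(OMe)2, acetone, rt
Reagents that add atoms: 2,2-dimethoxypropane COC(C)(C)OC
Why: Acid-catalysed methanolysis of the silyl ether and ketalisation of the freed 1,3-diol in one flask; because O-3 and C18 are trans on ring A the dioxane is trans-fused and holds C19 axial, and the quaternary α-carbon rules out dehydration.

Step 5
Reactants: 7 acetonide ketone
Product: 9 α-methyl ketone (methyl on C10; both epimers), via lithium enolate 8 (not isolated)
Conditions: LiN(i-Pr)2, THF, −78 °C; MeI, −78 to 0 °C
Reagents that add atoms: iodomethane CI; lithium diisopropylamide [Li+].CC(C)[N-]C(C)C (supplies only the lithium of 8)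
Why: Kinetic enolate alkylation, regiochemically unambiguous because C4 is quaternary and only C10 can be deprotonated; the configuration of the new methine does not matter since it becomes sp2 in step 6.

Step 6
Reactants: 9 α-methyl ketone
Product: 11 enol triflate (C5–OTf; C5=C10), via lithium enolate 10 (not isolated)
Conditions: LiN(i-Pr)2, THF, −78 to 0 °C; PhNTf2, 0 °C to rt
Reagents that add atoms: N-phenylbis(trifluoromethanesulfonimide) O=S(=O)(N(c1ccccc1)S(=O)(=O)C(F)(F)F)C(F)(F)F; lithium diisopropylamide [Li+].CC(C)[N-]C(C)C (supplies only the lithium of 10)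
Why: Enol triflate formation from the only possible, tetrasubstituted enolate, as practised on 2,2,6-trialkylcyclohexanones, fixes the C5=C10 double bond.

Step 7
Reactants: 11 enol triflate; 12 potassium vinyltrifluoroborate
Product: 13 ring A diene (4aS,8aR)-2,2,4a,6-tetramethyl-5-vinyl-4a,7,8,8a-tetrahydro-4H-1,3-benzodioxine
Conditions: PdCl2(dppf)·CH2Cl2 (5 mol%), Cs2CO3, THF/H2O (9:1), 70 °C
Reagents that add atoms: none
Why: Suzuki–Miyaura vinylation of an alkenyl triflate keeps the ring double bond in place and adds C6=C7, and the basic medium leaves the acetonide untouched.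

Step 8
Reactants: 13 ring A diene; 14 citraconic anhydride
Product: 15 endo adduct: ring B cyclohexene (C5=C6) 3,18-acetonide with the anhydride cis-fused on the β face of C8 and C9 (C11 carbonyl on C9); C20, H-9 and C17 all α
Conditions: 14 (3 equiv), BHT (cat.), toluene, 110 °C, sealed tube
Reagents that add atoms: none
Why: Concerted, suprafacial thermal [4+2] cycloaddition (normal-electron-demand Diels–Alder reaction), the known behaviour of 2-methyl-1-vinylcyclohexenes towards maleic and citraconic anhydride. Ring B closes as a cyclohexene by intermolecular annulation, both sigma bonds (C7–C8 and C9–C10) forming in the same event while the diene collapses to C5=C6. C10 is set by the face of attack: the trans-fused acetonide freezes ring A in the half-chair whose C19 methyl stands pseudo-axial on the α face, so 14 should come in from the β face and push C20 to α. C9 and C8 are set by endo orientation together with the cis geometry of 14: since C1 is held back in ring A, C20 is the inward-pointing diene substituent and ends cis to the exo groups H-9 and C17, while both carbonyl carbons end β. Regiocontrol is also needed and is steric, because the methyl-bearing alkene carbon of 14 can bond to the unsubstituted C7 but hardly to C10, which would join two fully substituted carbons. BHT and a temperature below about 120 °C hold back polymerisation and the 1,5-hydrogen shift of the diene.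

Step 9
Reactants: 15 endo adduct
Product: 16 half ester: β-CO2Me (C11) on C9; β-CO2H and α-CH3 on C8
Conditions: MeOH, DMAP (cat.), 40 °C
Reagents that add atoms: methanol CO
Why: Alcoholysis of a cyclic anhydride, in which the nucleophile can reach the carbonyls only over the convex face of the cis-fused bicycle, where the C11 carbonyl is flanked by H-9 but the other one by C17, so the ester should form at C11 without touching a stereocentre.

Step 10
Reactants: 16 half ester
Product: 18 keto ester: β-acetyl and α-CH3 on C8; β-CO2Me on C9; C5=C6, via acid chloride 17 (not isolated)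
Conditions: 1-chloro-N,N,2-trimethylpropenylamine, CH2Cl2, 0 °C; then Me2CuLi (from MeLi and CuI), Et2O, −78 °C
Reagents that add atoms: lithium dimethylcuprate [Li+].C[Cu-]C; 1-chloro-N,N,2-trimethylprop-1-en-1-amine CC(C)=C(Cl)N(C)C (supplies only the chlorine of 17)
Why: Neutral conversion of the hindered acid into its chloride with the α-chloroenamine (no HCl, so the acetonide survives) followed at once by acylation of lithium dimethylcuprate, a ketone synthesis that stops at the ketone and ignores the ester, the alkene and the acetal; C8 and C9 are not touched.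

Step 11
Reactants: 18 keto ester
Product: 19 trans-decalin keto ester (C5–C6 saturated; H-5 β, anti to C20)
Conditions: Mn(dpm)3 (10 mol%), PhSiH3, t-BuOOH, i-PrOH, rt
Reagents that add atoms: none
Why: Metal-hydride hydrogen atom transfer (MHAT) hydrogenation: a hydrogen atom adds to C6 and the tertiary C5 radical should take its second hydrogen on the β face, away from the two flanking axial methyl groups C19 and C20, which gives the trans ring fusion; the step is placed before the peracid oxidation so that no alkene remains to be epoxidised.

Step 12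
Reactants: 19 trans-decalin keto ester
Product: 20 8β-acetoxy ester (β-OAc and α-CH3 on C8; β-CO2Me on C9)
Conditions: mCPBA, NaHCO3, CH2Cl2, rt to 40 °C
Reagents that add atoms: 3-chloroperbenzoic acid OOC(=O)c1cccc(Cl)c1
Why: Baeyer–Villiger oxidation, in which the fully substituted C8 migrates far better than methyl and does so with retention, so that the β-acetyl group is replaced by a β-acetoxy group and C17 stays α.

Step 13
Reactants: 20 8β-acetoxy ester
Product: 21 8β,11-diol 3,18-acetonide
Conditions: LiAlH4, THF, 0 to 60 °C
Reagents that add atoms: none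
Why: Hydride reduction of both esters in one operation, the hindered C11 ester to the primary alcohol and the acetate to the free tertiary 8-OH, with no epimerisable carbonyl left on C9.

Step 14
Reactants: 21 8β,11-diol
Product: 22 8β-hydroxy-11-aldehyde (CHO axial, β on C9)
Conditions: Dess–Martin periodinane, CH2Cl2, 0 °C to rt
Reagents that add atoms: none
Why: Dess–Martin oxidation, which can act only on the primary C11 alcohol and runs without base, so that the axial aldehyde is exposed neither to epimerisation at C9 nor to retro-aldol cleavage or β-elimination of the 8-OH.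

Step 15
Reactants: 22 hydroxy aldehyde
Product: 23 9β-vinyl-8β-ol (C11=C12) 3,18-acetonide
Conditions: RhCl(PPh3)3 (2.5 mol%), PPh3, TMSCHN2, i-PrOH, THF, rt
Reagents that add atoms: trimethylsilyldiazomethane C[Si](C)(C)C=[N+]=[N-]
Why: Wittig methylenation in its rhodium-catalysed form, where Ph3P=CH2 is released slowly from TMSCHN2, PPh3 and i-PrOH in a salt-free and nearly neutral medium, a known answer to base-sensitive, epimerisable aldehydes that also tolerates the free hydroxyl group.

Step 16
Reactants: 23 vinyl compound; 24 chloroprene (2-chlorobuta-1,3-diene, stabilised solution in xylene)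
Product: 26 labda-13(16),14-diene 8β-ol 3,18-acetonide, via B-alkyl-9-BBN 25 (not isolated)
Conditions: 9-BBN-H, THF, rt; then aq. K3PO4, 24, Pd(OAc)2/SPhos (5/10 mol%), THF, 50 °C
Reagents that add atoms: 9-borabicyclo[3.3.1]nonane B1C2CCCC1CCC2 (supplies only the boryl group of 25)
Why: Anti-Markovnikov hydroboration of the only alkene and B-alkyl Suzuki–Miyaura coupling of the primary borane with the alkenyl chloride forge C12–C13 and bring in the 2-substituted butadiene in one flask without touching a stereocentre.

Step 17
Reactants: 26 diene acetonide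
Product: 27 3α,8β,18-triol
Conditions: AcOH/THF/H2O (3:1:1), 40 °C
Reagents that add atoms: none
Why: Mild acid hydrolysis of the isopropylidene acetal, with an acid too weak to ionise the tertiary 8-OH or to protonate the diene.

Step 18
Reactants: 27 triol
Product: 29 3-O-acetyl-18-O-TBS derivative, via 18-O-TBS ether 28 (not isolated)
Conditions: TBSCl (1.1 equiv), imidazole, CH2Cl2, 0 °C; then Ac2O, DMAP (cat.), pyridine, rt
Reagents that add atoms: tert-butyldimethylsilyl chloride C[Si](C)(Cl)C(C)(C)C; acetic anhydride CC(=O)OC(C)=O
Why: Rate-controlled silylation of the only primary alcohol followed in the same flask by DMAP-catalysed acetylation of the secondary 3-OH, the hindered tertiary 8-OH being too slow to react under these conditions.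

Step 19
Reactants: 29 3-O-acetyl-18-O-TBS derivative
Product: 30 target CNP0313672.1
Conditions: HF·pyridine, pyridine/THF, 0 °C to rt
Reagents that add atoms: none
Why: Fluoride-driven cleavage of the primary silyl ether under buffered, weakly acidic conditions, which avoids the free alkoxide that could carry the acetyl group from O-3 to O-18 and leaves the diene and the tertiary alcohol alone, should give the target.

Compound list
1 | 2-methylcyclohexane-1,3-dione | CC1C(=O)CCCC1=O | starting material
2 | formaldehyde (37% aqueous) | C=O | starting material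
3 | 2-(hydroxymethyl)-2-methylcyclohexane-1,3-dione | CC1(CO)C(=O)CCCC1=O | intermediate
4 | 2-[(tert-butyldimethylsilyloxy)methyl]-2-methylcyclohexane-1,3-dione | CC1(CO[Si](C)(C)C(C)(C)C)C(=O)CCCC1=O | intermediate
5 | (2S,3R)-2-[(tert-butyldimethylsilyloxy)methyl]-3-hydroxy-2-methylcyclohexan-1-one (OH trans to CH2OTBS) | O=C1CCC[C@@H](O)[C@]1(C)CO[Si](C)(C)C(C)(C)C | intermediate
6 | (2S,3R)-3-hydroxy-2-(hydroxymethyl)-2-methylcyclohexan-1-one (not isolated) | O=C1CCC[C@@H](O)[C@]1(C)CO | intermediate
7 | (4aS,8aR)-2,2,4a-trimethylhexahydro-1,3-benzodioxin-5-one, trans-fused | O=C1CCC[C@H]2OC(C)(C)OC[C@]12C | intermediate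
8 | lithium enolate of 7 (not isolated) | [Li+].[O-]C1=CCC[C@H]2OC(C)(C)OC[C@]12C | intermediate
9 | (4aS,8aR)-2,2,4a,6-tetramethylhexahydro-1,3-benzodioxin-5-one, both C10 epimers (centre left open, erased in step 6) | O=C1C(C)CC[C@H]2OC(C)(C)OC[C@]12C | intermediate
10 | lithium enolate of 9, tetrasubstituted (not isolated) | [Li+].[O-]C1=C(C)CC[C@H]2OC(C)(C)OC[C@]12C | intermediate
11 | (4aS,8aR)-2,2,4a,6-tetramethyl-4a,7,8,8a-tetrahydro-4H-1,3-benzodioxin-5-yl triflate | O=S(=O)(OC1=C(C)CC[C@H]2OC(C)(C)OC[C@]12C)C(F)(F)F | intermediate
12 | potassium vinyltrifluoroborate | [K+].C=C[B-](F)(F)F | starting material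
13 | ring A diene, (4aS,8aR)-2,2,4a,6-tetramethyl-5-vinyl-4a,7,8,8a-tetrahydro-4H-1,3-benzodioxine | C=CC1=C(C)CC[C@H]2OC(C)(C)OC[C@]12C | intermediate
14 | citraconic anhydride | CC1=CC(=O)OC1=O | starting material
15 | endo adduct, ring B cyclohexene with β cis-fused anhydride; C20, H-9, C17 α | C[C@]12CC=C3[C@@](C)(CC[C@H]4OC(C)(C)OC[C@]34C)[C@H]1C(=O)OC2=O | intermediate
16 | half ester, C11 methyl ester on C9, free acid on C8 | COC(=O)[C@@H]1[C@]2(C)CC[C@H]3OC(C)(C)OC[C@]3(C)C2=CC[C@]1(C)C(=O)O | intermediate
17 | acid chloride of 16 (not isolated) | COC(=O)[C@@H]1[C@]2(C)CC[C@H]3OC(C)(C)OC[C@]3(C)C2=CC[C@]1(C)C(=O)Cl | intermediate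
18 | keto ester, 8β-acetyl, C5=C6 | COC(=O)[C@@H]1[C@]2(C)CC[C@H]3OC(C)(C)OC[C@]3(C)C2=CC[C@]1(C)C(C)=O | intermediate
19 | trans-decalin keto ester, H-5 β | COC(=O)[C@@H]1[C@]2(C)CC[C@H]3OC(C)(C)OC[C@]3(C)[C@H]2CC[C@]1(C)C(C)=O | intermediate
20 | 8β-acetoxy C11 methyl ester | COC(=O)[C@@H]1[C@]2(C)CC[C@H]3OC(C)(C)OC[C@]3(C)[C@H]2CC[C@]1(C)OC(C)=O | intermediate
21 | 8β,11-diol 3,18-acetonide | OC[C@@H]1[C@]2(C)CC[C@H]3OC(C)(C)OC[C@]3(C)[C@H]2CC[C@]1(C)O | intermediate
22 | 8β-hydroxy-11-aldehyde 3,18-acetonide | O=C[C@@H]1[C@]2(C)CC[C@H]3OC(C)(C)OC[C@]3(C)[C@H]2CC[C@]1(C)O | intermediate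
23 | 9β-vinyl-8β-ol 3,18-acetonide | C=C[C@@H]1[C@]2(C)CC[C@H]3OC(C)(C)OC[C@]3(C)[C@H]2CC[C@]1(C)O | intermediate
24 | chloroprene (2-chlorobuta-1,3-diene) | C=CC(Cl)=C | starting material
25 | C12 B-alkyl-9-BBN (not isolated) | C1CC2CCCC(C1)B2CC[C@@H]1[C@]2(C)CC[C@H]3OC(C)(C)OC[C@]3(C)[C@H]2CC[C@]1(C)O | intermediate
26 | labda-13(16),14-dien-8β-ol 3,18-acetonide (9β side chain) | C=CC(=C)CC[C@@H]1[C@]2(C)CC[C@H]3OC(C)(C)OC[C@]3(C)[C@H]2CC[C@]1(C)O | intermediate
27 | 3α,8β,18-triol | C=CC(=C)CC[C@@H]1[C@]2(C)CC[C@@H](O)[C@](C)(CO)[C@H]2CC[C@]1(C)O | intermediate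
28 | 18-O-TBS ether of 27 (not isolated) | C=CC(=C)CC[C@@H]1[C@]2(C)CC[C@@H](O)[C@](C)(CO[Si](C)(C)C(C)(C)C)[C@H]2CC[C@]1(C)O | intermediate
29 | 3-O-acetyl-18-O-TBS derivative | C=CC(=C)CC[C@@H]1[C@]2(C)CC[C@@H](OC(C)=O)[C@](C)(CO[Si](C)(C)C(C)(C)C)[C@H]2CC[C@]1(C)O | intermediate
30 | CNP0313672.1, (3R,4S,5S,8S,9R,10R)-3-acetoxylabda-13(16),14-diene-8,18-diol | C=CC(=C)CC[C@@H]1[C@]2(C)CC[C@@H](OC(C)=O)[C@](C)(CO)[C@H]2CC[C@]1(C)O | target

Total step count: 19. Longest linear sequence: 19 (all partners added along the line are commercial).

Steps most likely to fail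

Step 8 (cycloaddition). The diene is twisted and carries a fully substituted terminus. The addition may therefore be slower than the 1,5-hydrogen shift and polymerisation of the diene, and crowding next to C4 may erode the endo and facial preference. The fallback makes the diene more electron-rich with an oxygen on C6 that is deleted afterwards, and it sets out from triflate 11.
- Carbonylative Stille coupling (CO, Me4Sn, Pd(PPh3)4, LiCl, THF) gives the 5-acetyl enone F1.
- Soft enolisation at the acetyl methyl (TBSOTf, Et3N, CH2Cl2) gives the 6-silyloxy diene F2.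
- F2 should add 14 at lower temperature, under the same steric regio-, endo and facial control, to give the silyl enol ether adduct F3.
- CsF and PhNTf2 in DME turn F3 into the C6 enol triflate F4.
- Reduction with Bu3SnH, LiCl and Pd(PPh3)4 replaces the triflate by hydrogen, which comes back to the route at 15.

Step 9 (anhydride opening). Methanol may prefer the carbonyl on C8, so that the differentiation of the two carbonyls is lost or inverted. The fallback turns that same accessibility to account with a carbon nucleophile and sets out from 15. MeMgBr (1 equiv, THF, −78 °C) adds to the more accessible carbonyl and stops at the keto carboxylate, giving the 8-acetyl 11-oic acid F5. Esterification of F5 with TMSCHN2 comes back to the route at 18.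

Step 16 (diene installation). Oxidative addition of the chlorodiene may be slow compared with its polymerisation and with protodeboronation of the hindered borane. The fallback assembles the diene from two C2 units and sets out from 23 through the same borane 25. Coupling with excess 1,1-dichloroethene (Pd2(dba)3, XantPhos, K3PO4, THF) should stop after the first, more reactive C–Cl bond and give the 13-chloro-13(16)-ene F6. A second Suzuki–Miyaura coupling of F6 with 12 (Pd(OAc)2, SPhos, Cs2CO3, THF/H2O) comes back to the route at 26.

Further compounds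
F1 | step 8 | 5-acetyl enone (ring A 3,18-acetonide, acetyl on C5, C5=C10) | CC(=O)C1=C(C)CC[C@H]2OC(C)(C)OC[C@]12C
F2 | step 8 | 6-silyloxy diene (C7=C6(OTBS)–C5=C10) | C=C(O[Si](C)(C)C(C)(C)C)C1=C(C)CC[C@H]2OC(C)(C)OC[C@]12C
F3 | step 8 | silyl enol ether adduct (as 15 with OTBS on C6) | C[C@]12CC(O[Si](C)(C)C(C)(C)C)=C3[C@@](C)(CC[C@H]4OC(C)(C)OC[C@]34C)[C@H]1C(=O)OC2=O
F4 | step 8 | C6 enol triflate (as 15 with OTf on C6) | C[C@]12CC(OS(=O)(=O)C(F)(F)F)=C3[C@@](C)(CC[C@H]4OC(C)(C)OC[C@]34C)[C@H]1C(=O)OC2=O
F5 | step 9 | 8-acetyl 11-oic acid (as 18 with CO2H on C9) | OC(=O)[C@@H]1[C@]2(C)CC[C@H]3OC(C)(C)OC[C@]3(C)C2=CC[C@]1(C)C(C)=O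
F6 | step 16 | 13-chloro-13(16)-ene (14,15-dinor analogue of 26) | C=C(Cl)CC[C@@H]1[C@]2(C)CC[C@H]3OC(C)(C)OC[C@]3(C)[C@H]2CC[C@]1(C)O
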